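**Strategy.** Ring C (C1, C10–C14; eunicellane numbering) is cut across into two three-carbon units: the acetone-like triad C10–C11–C12 around the future carbinol C11, and the α-isopropyl enal triad C13–C14–C1. Both are held in one achiral ester, the acetoacetate of a γ-hydroxy enal, whose ester carbonyl is C9 and whose OCH2 is C2. A Michael/aldol-condensation domino forms C1–C10 and C12–C13 in one flask, closing ring C and a temporary γ-lactone that enforces the cis C1/C10 relationship and sets C14. The lactone later steers C11 hydration and opens to the C9 and C2 handles; the ten-membered ring is closed last at C8–C9.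

Key step: step 3

Remark: atoms are numbered as in eunicellanes (ring C = C1, C10–C14; ten-membered ring = C1–C10); in step 3, the pseudo-enantiomer of the cinchona base that gives the C1 configuration of the target is the one used.

Step 1
Reactants: 1 3-methylbutanal (isovaleraldehyde)
Product: 2 3-methyl-2-methylidenebutanal (2-isopropylacrolein)
Conditions: 37% aq. CH2O, pyrrolidine (10 mol %), EtCO2H (10 mol %), i-PrOH, 45 °C
Reagents that add atoms: formaldehyde, C=O
Why: Amine-catalysed Mannich condensation with formaldehyde followed by β-elimination of the amine (α-methylenation of an aldehyde) should work on this unbranched α-CH2 aldehyde; no stereocenter is formed.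

Step 2
Reactants: 2 3-methyl-2-methylidenebutanal; 3 prop-2-en-1-yl 3-oxobutanoate (allyl acetoacetate)
Product: 4 (2E)-4-oxo-3-(propan-2-yl)but-2-en-1-yl 3-oxobutanoate
Conditions: second-generation Hoveyda–Grubbs catalyst, RuCl2(H2IMes)(=CH-C6H4-2-OiPr) (5 mol %), 2 (3 equiv), CH2Cl2, 40 °C
Reagents that add atoms: none
Why: Olefin cross-metathesis between a terminal allyl ester and a 2-substituted acrolein, driven by loss of ethene, should give the trisubstituted enal as the thermodynamically preferred (E)-isomer (CHO trans to CH2O); no stereocenter is formed.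

Step 3
Reactants: 4 (2E)-4-oxo-3-(propan-2-yl)but-2-en-1-yl 3-oxobutanoate
Product: 6 (3aR,4S,7aR)-4-(propan-2-yl)-3a,4-dihydro-2-benzofuran-1,7(3H,7aH)-dione, via lactone aldehyde 5 (not isolated)
Conditions: 9-O-benzylcupreine or 9-O-benzylcupreidine (10 mol %, pseudo-enantiomer matched to the required C1 configuration), toluene (0.05 M), rt; then p-TsOH·H2O (20 mol %), 50 °C, same flask
Reagents that add atoms: none
Why: The quinuclidine nitrogen of the bifunctional cinchona base deprotonates the acetoacetate while its phenolic OH binds the enal, and the C10 enolate adds to C1 (Michael) to give lactone aldehyde 5; on acidification the methyl-ketone enol (C12) adds to the C13 aldehyde and water is lost (aldol condensation) to give enone 6. The closest known reaction type is the base- or amine-catalysed Michael/aldol-condensation domino of β-keto esters with enals that gives cyclohexenones (a [3+3] annulation), here made intramolecular through the ester. The γ-lactone closes 5-exo-trig and ring C closes 6-(enolendo)-exo-trig, followed by dehydration. C1 is set by the face of the enal that the chiral base leaves open; C10, acidic between two carbonyls, should settle as the cis-fused lactone (a trans-fused γ-lactone is strained); C14, epimerisable α to the aldehyde in 5 and γ to the enone in 6, should settle with isopropyl trans to the lactone CH2 on the convex face. The step needs C-alkylation at C1 over intermolecular Knoevenagel or Michael oligomerisation, which the tether, the (E)-geometry (no intramolecular Knoevenagel is possible) and the dilution secure, and only C12 can reach C13 in a ring of workable size (attack by C10 would give a cyclobutane).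

Step 4
Reactants: 6 (3aR,4S,7aR)-4-(propan-2-yl)-3a,4-dihydro-2-benzofuran-1,7(3H,7aH)-dione
Product: 7 (3aR,4R,7aR)-4-(propan-2-yl)-3a,4,5,6-tetrahydro-2-benzofuran-1,7(3H,7aH)-dione
Conditions: H2 (1 atm), 10% Pd/C, EtOAc, rt
Reagents that add atoms: none
Why: Heterogeneous catalytic hydrogenation saturates the only C=C (C12=C13) without touching ketone or lactone, creates no stereocenter and removes the vinylogous acidity of C14–H, so that C14 is fixed from here on.

Step 5
Reactants: 7 (3aR,4R,7aR)-4-(propan-2-yl)-3a,4,5,6-tetrahydro-2-benzofuran-1,7(3H,7aH)-dione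
Product: 8 (3aR,4R,7aR)-7-methylidene-4-(propan-2-yl)hexahydro-2-benzofuran-1(3H)-one
Conditions: Zn, CH2Br2, TiCl4, THF/CH2Cl2, 0 °C to rt; aq. NaHCO3
Reagents that add atoms: dibromomethane, BrCBr
Why: Lombardo methylenation uses a non-basic geminal dimetallic reagent that should olefinate the ketone of the enolisable β-keto lactone chemoselectively over the lactone carbonyl; no stereocenter is formed and neutral work-up keeps the β,γ-alkene from moving into conjugation.

Step 6
Reactants: 8 (3aR,4R,7aR)-7-methylidene-4-(propan-2-yl)hexahydro-2-benzofuran-1(3H)-one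
Product: 9 (3aR,4R,7R,7aR)-7-hydroxy-7-methyl-4-(propan-2-yl)hexahydro-2-benzofuran-1(3H)-one
Conditions: Co(acac)2 (20 mol %), PhSiH3, O2 (1 atm), THF/i-PrOH, rt; then aq. Na2S2O3
Reagents that add atoms: dioxygen, O=O
Why: Mukaiyama hydration (cobalt-hydride hydrogen-atom transfer to the CH2 terminus, O2 capture of the tertiary C11 radical, reduction of the peroxide) gives the Markovnikov tertiary alcohol, and O2 should approach the planar C11 radical from the convex face of the cis-fused bicycle, anti to the lactone ring, which sets C11 with OH cis to H10 as in the target.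

Step 7
Reactants: 9 (3aR,4R,7R,7aR)-7-hydroxy-7-methyl-4-(propan-2-yl)hexahydro-2-benzofuran-1(3H)-one
Product: 10 (3aR,4R,7R,7aR)-7-methyl-4-(propan-2-yl)-7-[(triethylsilyl)oxy]hexahydro-2-benzofuran-1(3H)-one
Conditions: TESOTf, 2,6-lutidine, CH2Cl2, −78 to 0 °C
Reagents that add atoms: triethylsilyl trifluoromethanesulfonate, CC[Si](CC)(CC)OS(=O)(=O)C(F)(F)F
Why: Silylation of a hindered tertiary alcohol with a silyl triflate and 2,6-lutidine is standard, and the TES ether prevents retro-aldol cleavage and chelation at the later β-oxygenated C9 aldehyde; no stereocenter is affected.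

Step 8
Reactants: 10 (3aR,4R,7R,7aR)-7-methyl-4-(propan-2-yl)-7-[(triethylsilyl)oxy]hexahydro-2-benzofuran-1(3H)-one
Product: 11 (1R,2R,5R,6R)-6-(hydroxymethyl)-N-methoxy-N,2-dimethyl-5-(propan-2-yl)-2-[(triethylsilyl)oxy]cyclohexane-1-carboxamide
Conditions: MeNH(OMe)·HCl, AlMe3, CH2Cl2, 0 °C to rt
Reagents that add atoms: N,O-dimethylhydroxylamine hydrochloride, CNOC.Cl
Why: Weinreb aminolysis of a γ-lactone with the dimethylaluminium amide cleaves the acyl–oxygen bond, giving the C9 amide and the free C2 alcohol without touching C10; the product is used crude because γ-hydroxy amides relactonise.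

Step 9
Reactants: 11 (1R,2R,5R,6R)-6-(hydroxymethyl)-N-methoxy-N,2-dimethyl-5-(propan-2-yl)-2-[(triethylsilyl)oxy]cyclohexane-1-carboxamide
Product: 12 (1R,2R,5R,6R)-6-formyl-N-methoxy-N,2-dimethyl-5-(propan-2-yl)-2-[(triethylsilyl)oxy]cyclohexane-1-carboxamide
Conditions: Dess–Martin periodinane, CH2Cl2, 0 °C to rt
Reagents that add atoms: none
Why: Dess–Martin oxidation converts the primary alcohol into the C2 aldehyde under neutral conditions that should not epimerise C1, whose equatorial formyl group is already the favoured arrangement.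

Step 10
Reactants: 12 (1R,2R,5R,6R)-6-formyl-N-methoxy-N,2-dimethyl-5-(propan-2-yl)-2-[(triethylsilyl)oxy]cyclohexane-1-carboxamide
Product: 13 (1R,2R,5R,6R)-6-[(1Z)-2-iodoprop-1-en-1-yl]-N-methoxy-N,2-dimethyl-5-(propan-2-yl)-2-[(triethylsilyl)oxy]cyclohexane-1-carboxamide
Conditions: [Ph3PCH2CH3]I, n-BuLi, THF, rt; I2, −78 °C; NaHMDS, −20 °C; then 12, −78 to −20 °C
Reagents that add atoms: ethyltriphenylphosphonium iodide, CC[P+](c1ccccc1)(c1ccccc1)c1ccccc1.[I-]; iodine, II
Why: Stork–Zhao olefination with the α-iodo ylide Ph3P=C(I)CH3 proceeds under kinetic control through the cis-oxaphosphetane and should give the (Z)-2-iodoalkene (C1 and iodine cis), the geometry that becomes the 2Z alkene.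

Step 11
Reactants: 14 prop-2-enal (acrolein); 15 methyl prop-2-enoate (methyl acrylate)
Product: 16 methyl 3-hydroxy-2-methylidenepent-4-enoate (racemic)
Conditions: DABCO (10 mol %), 15 as solvent, rt
Reagents that add atoms: none
Why: Morita–Baylis–Hillman reaction, in which DABCO adds to the acrylate and the resulting zwitterionic enolate attacks the aldehyde carbonyl of acrolein, should give the racemic bis-allylic alcohol.

Step 12
Reactants: 16 methyl 3-hydroxy-2-methylidenepent-4-enoate (racemic)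
Product: 17 methyl (3R)-3-hydroxy-2-methylidenepent-4-enoate
Conditions: Ti(OiPr)4 (20 mol %), D-(−)-diisopropyl tartrate (24 mol %), t-BuOOH (0.6 equiv), 4 Å MS, CH2Cl2, −20 °C
Reagents that add atoms: none
Why: Sharpless kinetic resolution, in which the titanium–D-tartrate–peroxide complex should epoxidise the vinyl group of the (S)-alcohol much faster than that of the (R)-alcohol while the electron-poor acrylate alkene stays inert, leaves the (R)-alcohol (future C6) to be recovered at slightly above half conversion.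

Step 13
Reactants: 17 methyl (3R)-3-hydroxy-2-methylidenepent-4-enoate
Product: 18 methyl (3R)-3-{[tert-butyl(dimethyl)silyl]oxy}-2-methylidenepent-4-enoate
Conditions: TBSCl, imidazole, DMF, rt
Reagents that add atoms: tert-butyldimethylsilyl chloride, CC(C)(C)[Si](C)(C)Cl
Why: Standard imidazole-promoted silylation of a secondary alcohol protects O6 through the hydride, bromination and chromium steps; the stereocenter is untouched.

Step 14
Reactants: 18 methyl (3R)-3-{[tert-butyl(dimethyl)silyl]oxy}-2-methylidenepent-4-enoate; 13 (1R,2R,5R,6R)-6-[(1Z)-2-iodoprop-1-en-1-yl]-N-methoxy-N,2-dimethyl-5-(propan-2-yl)-2-[(triethylsilyl)oxy]cyclohexane-1-carboxamide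
Product: 20 methyl (3R,6Z)-3-{[tert-butyl(dimethyl)silyl]oxy}-7-[(1S,2R,3R,6R)-2-[methoxy(methyl)carbamoyl]-3-methyl-6-(propan-2-yl)-3-[(triethylsilyl)oxy]cyclohexyl]-6-methyl-2-methylidenehept-6-enoate, via alkylborane 19 (not isolated)
Conditions: 18 (1.5 equiv), 9-BBN-H, THF, rt; then 13, Pd(dppf)Cl2 (5 mol %), AsPh3, Cs2CO3, DMF/H2O, rt
Reagents that add atoms: none
Why: 9-BBN-H should hydroborate the monosubstituted vinyl group anti-Markovnikov (the conjugated, electron-poor acrylate alkene reacts far more slowly), and the B-alkyl Suzuki–Miyaura coupling of alkylborane 19 with vinyl iodide 13 proceeds with retention of alkene geometry, forming C3–C4 and the 2Z trisubstituted alkene.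

Step 15
Reactants: 20 methyl (3R,6Z)-3-{[tert-butyl(dimethyl)silyl]oxy}-7-[(1S,2R,3R,6R)-2-[methoxy(methyl)carbamoyl]-3-methyl-6-(propan-2-yl)-3-[(triethylsilyl)oxy]cyclohexyl]-6-methyl-2-methylidenehept-6-enoate
Product: 21 (1R,2R,5R,6S)-6-[(1Z,5R)-5-{[tert-butyl(dimethyl)silyl]oxy}-6-(hydroxymethyl)-2-methylhepta-1,6-dien-1-yl]-2-methyl-5-(propan-2-yl)-2-[(triethylsilyl)oxy]cyclohexane-1-carbaldehyde
Conditions: DIBAL-H (6 equiv), CH2Cl2, −78 °C; aq. Rochelle salt
Reagents that add atoms: none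
Why: DIBAL-H reduces the Weinreb amide only to the aldehyde stage (the chelated tetrahedral adduct survives until work-up) and the enoate by 1,2-reduction to the allylic alcohol; neutral work-up and use of the crude product should avoid epimerisation at C10.

Step 16
Reactants: 21 (1R,2R,5R,6S)-6-[(1Z,5R)-5-{[tert-butyl(dimethyl)silyl]oxy}-6-(hydroxymethyl)-2-methylhepta-1,6-dien-1-yl]-2-methyl-5-(propan-2-yl)-2-[(triethylsilyl)oxy]cyclohexane-1-carbaldehyde
Product: 22 (1R,2R,5R,6S)-6-[(1Z,5R)-6-(bromomethyl)-5-{[tert-butyl(dimethyl)silyl]oxy}-2-methylhepta-1,6-dien-1-yl]-2-methyl-5-(propan-2-yl)-2-[(triethylsilyl)oxy]cyclohexane-1-carbaldehyde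
Conditions: NBS, Me2S, CH2Cl2, −30 to 0 °C
Reagents that add atoms: N-bromosuccinimide, O=C1CCC(=O)N1Br
Why: Corey–Kim bromination (bromodimethylsulfonium activation of the alcohol, then SN2 displacement by bromide) should convert the primary allylic alcohol into the bromide under near-neutral conditions that tolerate the aldehyde and both silyl ethers.

Step 17
Reactants: 22 (1R,2R,5R,6S)-6-[(1Z,5R)-6-(bromomethyl)-5-{[tert-butyl(dimethyl)silyl]oxy}-2-methylhepta-1,6-dien-1-yl]-2-methyl-5-(propan-2-yl)-2-[(triethylsilyl)oxy]cyclohexane-1-carbaldehyde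
Product: 23 (1S,2Z,6R,9R,10S,11R,14R)-6-{[tert-butyl(dimethyl)silyl]oxy}-11-[(triethylsilyl)oxy]eunicella-2,7(16)-dien-9-ol
Conditions: CrCl2 (8 equiv), THF, 2 mM, slow addition of 22, rt
Reagents that add atoms: none
Why: Intramolecular Nozaki–Hiyama–Kishi allylation, in which CrCl2 inserts into the allylic C–Br bond and the carbon–chromium bond adds to the C9 aldehyde through a chair-like six-membered transition state under high dilution, forms C8–C9 and the ten-membered ring, and Felkin–Anh control by C10 together with 1,3-anti induction by the C11 silyloxy group should reinforce each other to give the (9R) carbinol.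

Step 18
Reactants: 23 (1S,2Z,6R,9R,10S,11R,14R)-6-{[tert-butyl(dimethyl)silyl]oxy}-11-[(triethylsilyl)oxy]eunicella-2,7(16)-dien-9-ol
Product: 24 (1S,2Z,6R,9R,10S,11R,14R)-eunicella-2,7(16)-diene-6,9,11-triol
Conditions: TBAF, THF, 0 °C to rt
Reagents that add atoms: none
Why: Fluoride cleaves both silyl ethers through Si–F bond formation and leaves the alkenes and all stereocenters untouched.

Step 19
Reactants: 24 (1S,2Z,6R,9R,10S,11R,14R)-eunicella-2,7(16)-diene-6,9,11-triol
Product: 25 (1S,2Z,6R,9R,10S,11R,14R)-11-hydroxyeunicella-2,7(16)-diene-6,9-diyl diacetate (CNP0303839.1)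
Conditions: Ac2O, pyridine, DMAP (cat.), CH2Cl2, 0 °C to rt
Reagents that add atoms: acetic anhydride, CC(=O)OC(C)=O
Why: DMAP-catalysed acetylation should esterify the two secondary alcohols (O6, O9) while the hindered tertiary C11 alcohol does not react under these mild conditions.

**Compound list**

1 | 3-methylbutanal (isovaleraldehyde) | CC(C)CC=O | starting material
2 | 3-methyl-2-methylidenebutanal (2-isopropylacrolein) | CC(C)C(=C)C=O | intermediate
3 | prop-2-en-1-yl 3-oxobutanoate (allyl acetoacetate) | CC(=O)CC(=O)OCC=C | starting material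
4 | (2E)-4-oxo-3-(propan-2-yl)but-2-en-1-yl 3-oxobutanoate | CC(=O)CC(=O)OC/C=C(/C=O)C(C)C | intermediate
5 | (2R)-2-[(3R,4R)-4-acetyl-5-oxooxolan-3-yl]-3-methylbutanal (lactone aldehyde; shown as the 3,4-cis epimer that closes ring C; C10 and C14 epimerise in the flask) | O=C3[C@@H](C(C)=O)[C@H](CO3)[C@@H](C(C)C)C=O | intermediate
6 | (3aR,4S,7aR)-4-(propan-2-yl)-3a,4-dihydro-2-benzofuran-1,7(3H,7aH)-dione (cis-fused; isopropyl trans to the lactone CH2) | O=C3[C@@H]2[C@H](CO3)[C@@H](C(C)C)C=CC2=O | intermediate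
7 | (3aR,4R,7aR)-4-(propan-2-yl)-3a,4,5,6-tetrahydro-2-benzofuran-1,7(3H,7aH)-dione | O=C3[C@@H]2[C@H](CO3)[C@@H](C(C)C)CCC2=O | intermediate
8 | (3aR,4R,7aR)-7-methylidene-4-(propan-2-yl)hexahydro-2-benzofuran-1(3H)-one | O=C3[C@@H]2[C@H](CO3)[C@@H](C(C)C)CCC2=C | intermediate
9 | (3aR,4R,7R,7aR)-7-hydroxy-7-methyl-4-(propan-2-yl)hexahydro-2-benzofuran-1(3H)-one | O=C3[C@@H]2[C@H](CO3)[C@@H](C(C)C)CC[C@@]2(C)O | intermediate
10 | (3aR,4R,7R,7aR)-7-methyl-4-(propan-2-yl)-7-[(triethylsilyl)oxy]hexahydro-2-benzofuran-1(3H)-one | O=C3[C@@H]2[C@H](CO3)[C@@H](C(C)C)CC[C@@]2(C)O[Si](CC)(CC)CC | intermediate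
11 | (1R,2R,5R,6R)-6-(hydroxymethyl)-N-methoxy-N,2-dimethyl-5-(propan-2-yl)-2-[(triethylsilyl)oxy]cyclohexane-1-carboxamide | CON(C)C(=O)[C@@H]2[C@H](CO)[C@@H](C(C)C)CC[C@@]2(C)O[Si](CC)(CC)CC | intermediate
12 | (1R,2R,5R,6R)-6-formyl-N-methoxy-N,2-dimethyl-5-(propan-2-yl)-2-[(triethylsilyl)oxy]cyclohexane-1-carboxamide | CON(C)C(=O)[C@@H]2[C@H](C=O)[C@@H](C(C)C)CC[C@@]2(C)O[Si](CC)(CC)CC | intermediate
13 | (1R,2R,5R,6R)-6-[(1Z)-2-iodoprop-1-en-1-yl]-N-methoxy-N,2-dimethyl-5-(propan-2-yl)-2-[(triethylsilyl)oxy]cyclohexane-1-carboxamide | CON(C)C(=O)[C@@H]2[C@H](/C=C(/C)I)[C@@H](C(C)C)CC[C@@]2(C)O[Si](CC)(CC)CC | intermediate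
14 | prop-2-enal (acrolein) | C=CC=O | starting material
15 | methyl prop-2-enoate (methyl acrylate) | C=CC(=O)OC | starting material
16 | methyl 3-hydroxy-2-methylidenepent-4-enoate (racemic) | C=CC(O)C(=C)C(=O)OC | intermediate
17 | methyl (3R)-3-hydroxy-2-methylidenepent-4-enoate | C=C[C@H](C(=C)C(=O)OC)O | intermediate
18 | methyl (3R)-3-{[tert-butyl(dimethyl)silyl]oxy}-2-methylidenepent-4-enoate | C=C[C@H](C(=C)C(=O)OC)O[Si](C)(C)C(C)(C)C | intermediate
19 | methyl (3R)-5-(9-borabicyclo[3.3.1]nonan-9-yl)-3-{[tert-butyl(dimethyl)silyl]oxy}-2-methylidenepentanoate (alkylborane) | COC(=O)C(=C)[C@@H](CCB1C2CCCC1CCC2)O[Si](C)(C)C(C)(C)C | intermediate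
20 | methyl (3R,6Z)-3-{[tert-butyl(dimethyl)silyl]oxy}-7-[(1S,2R,3R,6R)-2-[methoxy(methyl)carbamoyl]-3-methyl-6-(propan-2-yl)-3-[(triethylsilyl)oxy]cyclohexyl]-6-methyl-2-methylidenehept-6-enoate | CON(C)C(=O)[C@@H]2[C@H](/C=C(/C)CC[C@H](C(=C)C(=O)OC)O[Si](C)(C)C(C)(C)C)[C@@H](C(C)C)CC[C@@]2(C)O[Si](CC)(CC)CC | intermediate
21 | (1R,2R,5R,6S)-6-[(1Z,5R)-5-{[tert-butyl(dimethyl)silyl]oxy}-6-(hydroxymethyl)-2-methylhepta-1,6-dien-1-yl]-2-methyl-5-(propan-2-yl)-2-[(triethylsilyl)oxy]cyclohexane-1-carbaldehyde | O=C[C@@H]2[C@H](/C=C(/C)CC[C@H](C(=C)CO)O[Si](C)(C)C(C)(C)C)[C@@H](C(C)C)CC[C@@]2(C)O[Si](CC)(CC)CC | intermediate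
22 | (1R,2R,5R,6S)-6-[(1Z,5R)-6-(bromomethyl)-5-{[tert-butyl(dimethyl)silyl]oxy}-2-methylhepta-1,6-dien-1-yl]-2-methyl-5-(propan-2-yl)-2-[(triethylsilyl)oxy]cyclohexane-1-carbaldehyde | O=C[C@@H]2[C@H](/C=C(/C)CC[C@H](C(=C)CBr)O[Si](C)(C)C(C)(C)C)[C@@H](C(C)C)CC[C@@]2(C)O[Si](CC)(CC)CC | intermediate
23 | (1S,2Z,6R,9R,10S,11R,14R)-6-{[tert-butyl(dimethyl)silyl]oxy}-11-[(triethylsilyl)oxy]eunicella-2,7(16)-dien-9-ol | C=C1C[C@@H](O)[C@@H]2[C@H](/C=C(/C)CC[C@H]1O[Si](C)(C)C(C)(C)C)[C@@H](C(C)C)CC[C@@]2(C)O[Si](CC)(CC)CC | intermediate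
24 | (1S,2Z,6R,9R,10S,11R,14R)-eunicella-2,7(16)-diene-6,9,11-triol | C=C1C[C@@H](O)[C@@H]2[C@H](/C=C(/C)CC[C@H]1O)[C@@H](C(C)C)CC[C@@]2(C)O | intermediate
25 | (1S,2Z,6R,9R,10S,11R,14R)-11-hydroxyeunicella-2,7(16)-diene-6,9-diyl diacetate (CNP0303839.1) | C=C1C[C@@H](OC(C)=O)[C@@H]2[C@H](/C=C(/C)CC[C@H]1OC(C)=O)[C@@H](C(C)C)CC[C@@]2(C)O | target

**Step count.** Total: 19 steps. Longest linear sequence: 16 steps (steps 1–10 and 14–19); steps 11–13 make the C4–C8 fragment.

**Steps most likely to fail**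

Step 3. What may go wrong: insufficient enantiofacial discrimination at C1 by the non-covalently bound base on the hindered α-branched enal, and erosion by retro-Michael reaction before the aldol closure locks ring C. Fallback (sets out from 4, comes back at 7): the domino is run without chiral control (pyrrolidine/AcOH, toluene, 50 °C), which should give 6 together with its enantiomer (3aS,4R,7aS)-4-(propan-2-yl)-3a,4-dihydro-2-benzofuran-1,7(3H,7aH)-dione F1. Hydrogenation as in step 4 gives 7 together with (3aS,4S,7aS)-4-(propan-2-yl)-3a,4,5,6-tetrahydro-2-benzofuran-1,7(3H,7aH)-dione F2. The mixture is condensed with (S)-1-phenylethylamine (cat. AcOH, MgSO4, CH2Cl2) to the diastereomeric enaminolactones (3aR,4R)-7-{[(1S)-1-phenylethyl]amino}-4-(propan-2-yl)-3a,4,5,6-tetrahydro-2-benzofuran-1(3H)-one F3 and (3aS,4S)-7-{[(1S)-1-phenylethyl]amino}-4-(propan-2-yl)-3a,4,5,6-tetrahydro-2-benzofuran-1(3H)-one F4, which should be separable by crystallisation or chromatography. Mild acid hydrolysis of F3 (1 M HCl, THF) returns 7, the cis fusion being re-established at the epimerisable C10.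

Step 17. What may go wrong: intermolecular oligomerisation outrunning ten-membered ring closure, or epimerisation of the axial C9 aldehyde at C10 during its two-step handling. Fallback (sets out from 13 and 18, comes back at 23): the two fragment unions are made in the reverse order.
- DIBAL-H reduction of 13 gives (1R,2R,5R,6R)-6-[(1Z)-2-iodoprop-1-en-1-yl]-2-methyl-5-(propan-2-yl)-2-[(triethylsilyl)oxy]cyclohexane-1-carbaldehyde F5.
- DIBAL-H reduction of 18 gives (3R)-3-{[tert-butyl(dimethyl)silyl]oxy}-2-methylidenepent-4-en-1-ol F6, which is brominated (NBS, Me2S) to {[(3R)-2-(bromomethyl)penta-1,4-dien-3-yl]oxy}(tert-butyl)dimethylsilane F7.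
- Indium-mediated Barbier allylation of F5 with F7 (In, THF/H2O) forms C8–C9 intermolecularly under Felkin–Anh control and should give (1R,4R)-4-{[tert-butyl(dimethyl)silyl]oxy}-1-[(1S,2R,5R,6R)-6-[(1Z)-2-iodoprop-1-en-1-yl]-2-methyl-5-(propan-2-yl)-2-[(triethylsilyl)oxy]cyclohexyl]-3-methylidenehex-5-en-1-ol F8.
- Selective hydroboration of the monosubstituted vinyl group (9-BBN-H, or Cy2BH if the methylidene competes) gives the corresponding 6-(9-borabicyclo[3.3.1]nonan-9-yl)hexan-1-ol alkylborane F9 (not isolated). It is closed to 23 by intramolecular B-alkyl Suzuki–Miyaura coupling with the (Z)-vinyl iodide under high dilution (Pd(dppf)Cl2, AsPh3, Cs2CO3, DMF/THF/H2O).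

Step 2. What may go wrong: slow cross-metathesis of the hindered 1,1-disubstituted enal, so that homodimerisation of 3 and catalyst decay dominate. Fallback (sets out from 1, comes back at 4; step 1 is then not needed): a directed aldol condensation. Compound 1 is condensed with cyclohexylamine to N-(3-methylbutylidene)cyclohexanamine F10. Its aza-enolate (LDA, THF, −78 °C) is added to (tert-butyldimethylsilyloxy)acetaldehyde, and the adduct is hydrolysed and dehydrated with aqueous oxalic acid to (2E)-4-{[tert-butyl(dimethyl)silyl]oxy}-2-(propan-2-yl)but-2-enal F11. Desilylation (HF·pyridine, THF) gives (2E)-4-hydroxy-2-(propan-2-yl)but-2-enal F12, which is acetoacetylated with 2,2,6-trimethyl-4H-1,3-dioxin-4-one (toluene, 110 °C, acylketene capture) to give 4.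

**Further compounds**

F1 | step 3 | (3aS,4R,7aS)-4-(propan-2-yl)-3a,4-dihydro-2-benzofuran-1,7(3H,7aH)-dione (enantiomer of 6) | O=C3[C@H]2[C@@H](CO3)[C@H](C(C)C)C=CC2=O
F2 | step 3 | (3aS,4S,7aS)-4-(propan-2-yl)-3a,4,5,6-tetrahydro-2-benzofuran-1,7(3H,7aH)-dione (enantiomer of 7) | O=C3[C@H]2[C@@H](CO3)[C@H](C(C)C)CCC2=O
F3 | step 3 | (3aR,4R)-7-{[(1S)-1-phenylethyl]amino}-4-(propan-2-yl)-3a,4,5,6-tetrahydro-2-benzofuran-1(3H)-one | O=C3C2=C(N[C@@H](C)c4ccccc4)CC[C@H](C(C)C)[C@H]2CO3
F4 | step 3 | (3aS,4S)-7-{[(1S)-1-phenylethyl]amino}-4-(propan-2-yl)-3a,4,5,6-tetrahydro-2-benzofuran-1(3H)-one | O=C3C2=C(N[C@@H](C)c4ccccc4)CC[C@@H](C(C)C)[C@@H]2CO3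
F5 | step 17 | (1R,2R,5R,6R)-6-[(1Z)-2-iodoprop-1-en-1-yl]-2-methyl-5-(propan-2-yl)-2-[(triethylsilyl)oxy]cyclohexane-1-carbaldehyde | O=C[C@@H]2[C@H](/C=C(/C)I)[C@@H](C(C)C)CC[C@@]2(C)O[Si](CC)(CC)CC
F6 | step 17 | (3R)-3-{[tert-butyl(dimethyl)silyl]oxy}-2-methylidenepent-4-en-1-ol | C=C[C@H](C(=C)CO)O[Si](C)(C)C(C)(C)C
F7 | step 17 | {[(3R)-2-(bromomethyl)penta-1,4-dien-3-yl]oxy}(tert-butyl)dimethylsilane | C=C[C@H](C(=C)CBr)O[Si](C)(C)C(C)(C)C
F8 | step 17 | (1R,4R)-4-{[tert-butyl(dimethyl)silyl]oxy}-1-[(1S,2R,5R,6R)-6-[(1Z)-2-iodoprop-1-en-1-yl]-2-methyl-5-(propan-2-yl)-2-[(triethylsilyl)oxy]cyclohexyl]-3-methylidenehex-5-en-1-ol | C=C(C[C@@H](O)[C@@H]2[C@H](/C=C(/C)I)[C@@H](C(C)C)CC[C@@]2(C)O[Si](CC)(CC)CC)[C@@H](C=C)O[Si](C)(C)C(C)(C)C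
F9 | step 17 | (1R,4R)-6-(9-borabicyclo[3.3.1]nonan-9-yl)-4-{[tert-butyl(dimethyl)silyl]oxy}-1-[(1S,2R,5R,6R)-6-[(1Z)-2-iodoprop-1-en-1-yl]-2-methyl-5-(propan-2-yl)-2-[(triethylsilyl)oxy]cyclohexyl]-3-methylidenehexan-1-ol | C=C(C[C@@H](O)[C@@H]2[C@H](/C=C(/C)I)[C@@H](C(C)C)CC[C@@]2(C)O[Si](CC)(CC)CC)[C@@H](CCB3C4CCCC3CCC4)O[Si](C)(C)C(C)(C)C
F10 | step 2 | N-(3-methylbutylidene)cyclohexanamine | CC(C)CC=NC1CCCCC1
F11 | step 2 | (2E)-4-{[tert-butyl(dimethyl)silyl]oxy}-2-(propan-2-yl)but-2-enal | O=C/C(C(C)C)=C/CO[Si](C)(C)C(C)(C)C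
F12 | step 2 | (2E)-4-hydroxy-2-(propan-2-yl)but-2-enal | O=C/C(C(C)C)=C/CO
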